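**Retrosynthetic overview**
1. Target 22 ← Schenck ene reaction of singlet oxygen on the 7(11)-en-8-one 21 ← angeloylation of O-3 and acetylation of O-4 of the 3α,4α-diol 17 ← α-face OsO4 dihydroxylation of the C3=C4 alkene of dienone 16.
2. Feature used: the cis-3,4-dioxygenated carbons of ring A (C1–C5, C10) come from a C3=C4 alkene, which is the cyclohexene bond of a Diels–Alder adduct (diene C2=C3–C4=C5, dienophile C10=C1) whose tether C6–C9 is ring B (C5–C10). C7 is only fixed in the last step, so its earlier configuration can steer the cycloaddition and then be erased.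
3. 16 ← oxidation at C8 and β-elimination of O-11 from adduct 12 ← intramolecular Diels–Alder reaction of decatriene 11; rings A and B are formed together in this one step (bonds C1–C2 and C5–C10).
4. 11 ← diol 10 ← ester 9. C7 lies between C8 and C11 (an aldol-type 1,3-dioxygenated array), so it is set anti to a C8 carbinol by Fráter–Seebach alkylation of β-hydroxy ester 4 with dienyl bromide 7; C8 is carried as a carbinol tied to O-11 in an acetonide and is oxidised after the cycloaddition.
5. 4 ← copper-catalysed opening of epoxy ester 2 (from chlorohydrin ester 1) with isopropenyl Grignard 3; 7 ← enynol 5 by semihydrogenation and bromination.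

Key step: step 8

Remark: eudesmane numbering is used throughout (C11–C13 isopropyl unit, C14 on C10, C15 on C4); α is the face opposite the C10 methyl; compounds 1, 3, 5 and 18 are taken as purchased.

**Step 1**
Reactants: 1 ethyl (3R)-4-chloro-3-hydroxybutanoate
Product: 2 ethyl 2-[(2R)-oxiran-2-yl]acetate
Conditions: Ag2O (1.5 equiv), DME, 60 °C, dark
Reagents that add atoms: none
Why: Silver-assisted intramolecular Williamson closure (3-exo-tet) forms the epoxide under non-basic conditions that avoid β-elimination of the β-hydroxy ester; the carbinol carbon is not touched, so the R configuration is kept.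

**Step 2**
Reactants: 2 ethyl 2-[(2R)-oxiran-2-yl]acetate; 3 isopropenylmagnesium bromide
Product: 4 ethyl (3S)-3-hydroxy-5-methylhex-5-enoate
Conditions: 3 (1.5 equiv), CuBr·SMe2 (10 mol %), THF, −40 °C
Reagents that add atoms: isopropenylmagnesium bromide (compound 3), C=C(C)[Mg]Br
Why: Copper-catalysed Grignard opening of a terminal epoxide (SN2 at the unhindered CH2, faster than ester addition at −40 °C) brings in C10, C14 and C1; the carbinol centre (future C8) is untouched and its descriptor changes from R to S only through the CIP priorities.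

**Step 3**
Reactants: 5 (2E)-3-methylpent-2-en-4-yn-1-ol
Product: 6 (2E)-3-methylpenta-2,4-dien-1-ol
Conditions: H2 (1 atm), Lindlar catalyst (Pd on CaCO3, poisoned with Pb(OAc)2), quinoline, EtOAc/hexane, 0 °C
Reagents that add atoms: none
Why: Lindlar semihydrogenation should stop the terminal conjugated alkyne at the vinyl stage and leave the trisubstituted E alkene alone, giving the E diene.

**Step 4**
Reactants: 6 (2E)-3-methylpenta-2,4-dien-1-ol
Product: 7 (3E)-5-bromo-3-methylpenta-1,3-diene
Conditions: PBr3 (0.4 equiv), Et2O, −20 → 0 °C; used crude at once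
Reagents that add atoms: phosphorus tribromide, BrP(Br)Br
Why: Conversion of an allylic alcohol into the bromide through its phosphite ester (SN2); the primary conjugated dienyl bromide is the favoured allylic isomer and the E geometry should hold at low temperature.

**Step 5**
Reactants: 4 ethyl (3S)-3-hydroxy-5-methylhex-5-enoate; 7 (3E)-5-bromo-3-methylpenta-1,3-diene
Product: 9 ethyl (2S,3S)-3-hydroxy-5-methyl-2-[(2E)-3-methylpenta-2,4-dien-1-yl]hex-5-enoate, via dilithium alkoxide enolate 8 (not isolated)
Conditions: LiN(iPr)2 (2.2 equiv), THF, −78 → −20 °C; then 7, DMPU, −78 → −20 °C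
Reagents that add atoms: none
Why: Fráter–Seebach alkylation, in which the chelated dilithium alkoxide enolate is attacked by the allylic bromide on the face away from the carbinol side chain; this sets C7 as 2S, anti to the 3S carbinol (C8).

**Step 6**
Reactants: 9 ethyl (2S,3S)-3-hydroxy-5-methyl-2-[(2E)-3-methylpenta-2,4-dien-1-yl]hex-5-enoate
Product: 10 (3S,4S)-2,6-dimethyl-3-[(2E)-3-methylpenta-2,4-dien-1-yl]hept-6-ene-2,4-diol
Conditions: MeMgBr (5 equiv), CeCl3 (anhydrous), THF, −78 → 0 °C
Reagents that add atoms: methylmagnesium bromide, C[Mg]Br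
Why: Double addition of a methyl organometallic to the ester gives the tertiary C11 carbinol with C12 and C13; the cerium reagent suppresses enolisation of the intermediate methyl ketone, so C7 should keep its configuration.

**Step 7**
Reactants: 10 (3S,4S)-2,6-dimethyl-3-[(2E)-3-methylpenta-2,4-dien-1-yl]hept-6-ene-2,4-diol
Product: 11 (5S,6S)-2,2,4,4-tetramethyl-5-[(2E)-3-methylpenta-2,4-dien-1-yl]-6-(2-methylprop-2-en-1-yl)-1,3-dioxane
Conditions: 2,2-dimethoxypropane, PPTS (cat.), CH2Cl2, rt
Reagents that add atoms: 2,2-dimethoxypropane, COC(C)(C)OC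
Why: Acid-catalysed transketalisation of the 1,3-diol gives the six-membered acetonide, which protects both hydroxyls for the thermolysis and ties C7 and C8 into a ring with the two side arms trans; no stereocentre is affected.

**Step 8**
Reactants: 11 (5S,6S)-2,2,4,4-tetramethyl-5-[(2E)-3-methylpenta-2,4-dien-1-yl]-6-(2-methylprop-2-en-1-yl)-1,3-dioxane
Product: 12 8α,11-(isopropylidenedioxy)eudesm-3-ene (trans-fused octalin; 5α-H; 7α-H; 8β-H; 10β-CH3)
Conditions: toluene (0.02 M), BHT (cat.), base-washed sealed tube, 200 °C
Reagents that add atoms: none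
Why: A concerted, thermally allowed [4+2] cycloaddition joins the diene C2=C3–C4=C5 to the unactivated 1,1-disubstituted alkene C10=C1 and makes C1–C2 and C5–C10 in one event; the closest known reaction type is the thermal type 1 intramolecular Diels–Alder reaction of 1,3,9-decatrienes with a methallyl dienophile, which gives trans-fused, angularly methylated octalins. Ring A is closed as the new cyclohexene (C1, C2, C3=C4, C5, C10) by the cycloaddition itself, and ring B (C5–C10) is closed in the fused mode because the four-atom tether C6–C9 links the diene terminus C5 to the internal dienophile carbon C10. The new centres C5 and C10 are set relative to each other by the anti (tether-exo) transition state, in which the forming ring B is a chair and the C10 methyl lies under the diene, so H-5 and the C10 methyl end up trans. Their absolute sense comes from C7 and C8: the trans-fused dioxane forces the C7–C11 and C8–O bonds to be equatorial on that chair, which leaves one diene face open and places the C10 methyl cis to C11 (5α-H, 10β-CH3). The step needs trans over cis ring fusion and a single π-face; the first rests on the chair-like tether (the syn alternative must pass the ring-fused tether under the diene in a boat-like or eclipsed arrangement), the second on the locked equatorial substituents, and regiochemistry is fixed by the tether length. The E geometry at C4=C5 excludes a 1,5-hydrogen shift of the diene, and the acetonide carries no group that is labile at 200 °C.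

**Step 9**
Reactants: 12 8α,11-(isopropylidenedioxy)eudesm-3-ene
Product: 13 eudesm-3-ene-8α,11-diol
Conditions: AcOH/THF/H2O (3:1:1), 40 °C
Reagents that add atoms: none
Why: Mild acid hydrolysis of the isopropylidene acetal frees the 1,3-diol, and the trisubstituted C3=C4 alkene should be stable to dilute acetic acid.

**Step 10**
Reactants: 13 eudesm-3-ene-8α,11-diol
Product: 14 11-hydroxyeudesm-3-en-8-one
Conditions: Dess–Martin periodinane, NaHCO3, CH2Cl2, 0 °C → rt
Reagents that add atoms: none
Why: Dess–Martin oxidation converts the secondary C8 carbinol into the ketone and cannot oxidise the tertiary C11 alcohol; the auxiliary C8 stereocentre is erased here.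

**Step 11**
Reactants: 14 11-hydroxyeudesm-3-en-8-one
Product: 16 eudesma-3,7(11)-dien-8-one, via tertiary mesylate 15 (not isolated)
Conditions: MsCl, Et3N, CH2Cl2, 0 °C → rt; then DBU, rt
Reagents that add atoms: none
Why: Mesylation of the tertiary aldol hydroxyl (sulfene pathway) followed by E1cB elimination through the C7 enolate gives the conjugated 7(11)-enone, DBU moving any 11(12)-isomer into conjugation; the steering C7 stereocentre is erased.

**Step 12**
Reactants: 16 eudesma-3,7(11)-dien-8-one
Product: 17 3α,4α-dihydroxyeudesm-7(11)-en-8-one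
Conditions: OsO4 (2 mol %), NMO (1.5 equiv), acetone/H2O (4:1), 0 °C → rt
Reagents that add atoms: N-methylmorpholine N-oxide, C[N+]1([O-])CCOCC1; water, O (both oxygens are delivered through catalytic osmium tetroxide, O=[Os](=O)(=O)=O)
Why: Upjohn dihydroxylation, in which electrophilic OsO4 should react with the isolated trisubstituted C3=C4 alkene and not with the electron-poor tetrasubstituted enone; the suprafacial [3+2] addition on the α face, away from the axial C10 methyl, sets C3 (R) and C4 (S) as the 3α,4α-cis-diol.

**Step 13**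
Reactants: 17 3α,4α-dihydroxyeudesm-7(11)-en-8-one; 18 angelic acid
Product: 20 3α-angeloyloxy-4α-hydroxyeudesm-7(11)-en-8-one, via angelic 2,4,6-trichlorobenzoic anhydride 19 (not isolated)
Conditions: 18, 2,4,6-trichlorobenzoyl chloride, Et3N, toluene, rt; then 17, toluene, 80 °C
Reagents that add atoms: angelic acid (compound 18), C/C=C(/C)C(=O)O
Why: Yamaguchi esterification through the mixed anhydride should acylate only the secondary 3α-hydroxyl (the tertiary 4α-hydroxyl is too hindered) and, run without a nucleophilic catalyst, is expected to keep the Z geometry of the angelate.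

**Step 14**
Reactants: 20 3α-angeloyloxy-4α-hydroxyeudesm-7(11)-en-8-one
Product: 21 4α-acetoxy-3α-angeloyloxyeudesm-7(11)-en-8-one
Conditions: Ac2O (10 equiv), DMAP (1 equiv), Et3N, CH2Cl2, 40 °C
Reagents that add atoms: acetic anhydride, CC(=O)OC(C)=O
Why: DMAP-catalysed acyl transfer with excess anhydride is the standard way to esterify a tertiary alcohol; no stereocentre changes, and migration of the angelate from the secondary to the tertiary oxygen is thermodynamically uphill.

**Step 15**
Reactants: 21 4α-acetoxy-3α-angeloyloxyeudesm-7(11)-en-8-one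
Product: 22 4α-acetoxy-3α-angeloyloxy-7α-hydroperoxyeudesm-11-en-8-one (target)
Conditions: O2, hν (visible light), tetraphenylporphyrin (cat.), CH2Cl2, −20 °C
Reagents that add atoms: dioxygen, O=O
Why: Schenck ene reaction of singlet oxygen with the s-cis α-isopropylidene ketone; oxygen should add to C7 from the α face (the β face of ring B is screened by the axial C10 methyl), where only the C12/C13 methyl hydrogens are aligned for abstraction because the α-hydrogen on C6 is equatorial, so the 7α-hydroperoxide (7S) with the C11=C12 isopropenyl group is expected, while the electron-poor angelate should react much more slowly.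

**Compound list**
1 | ethyl (3R)-4-chloro-3-hydroxybutanoate | CCOC(=O)C[C@@H](O)CCl | starting material
2 | ethyl 2-[(2R)-oxiran-2-yl]acetate | CCOC(=O)C[C@@H]1CO1 | intermediate
3 | isopropenylmagnesium bromide | C=C(C)[Mg]Br | starting material
4 | ethyl (3S)-3-hydroxy-5-methylhex-5-enoate | CCOC(=O)C[C@@H](O)CC(C)=C | intermediate
5 | (2E)-3-methylpent-2-en-4-yn-1-ol | C#C/C(C)=C/CO | starting material
6 | (2E)-3-methylpenta-2,4-dien-1-ol | C=C/C(C)=C/CO | intermediate
7 | (3E)-5-bromo-3-methylpenta-1,3-diene | C=C/C(C)=C/CBr | intermediate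
8 | dilithium alkoxide enolate of 4 | CCOC([O-])=C[C@@H]([O-])CC(C)=C.[Li+].[Li+] | intermediate (not isolated)
9 | ethyl (2S,3S)-3-hydroxy-5-methyl-2-[(2E)-3-methylpenta-2,4-dien-1-yl]hex-5-enoate | CCOC(=O)[C@@H](C/C=C(C)/C=C)[C@@H](O)CC(C)=C | intermediate
10 | (3S,4S)-2,6-dimethyl-3-[(2E)-3-methylpenta-2,4-dien-1-yl]hept-6-ene-2,4-diol | C=C/C(C)=C/C[C@@H]([C@@H](O)CC(C)=C)C(C)(C)O | intermediate
11 | (5S,6S)-2,2,4,4-tetramethyl-5-[(2E)-3-methylpenta-2,4-dien-1-yl]-6-(2-methylprop-2-en-1-yl)-1,3-dioxane | C=C/C(C)=C/C[C@H]1[C@H](CC(C)=C)OC(C)(C)OC1(C)C | intermediate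
12 | 8α,11-(isopropylidenedioxy)eudesm-3-ene (trans-fused; 5α-H; 7α-H; 8β-H; 10β-CH3) | CC1(C)OC(C)(C)O[C@H]2C[C@@]3(C)CCC=C(C)[C@@H]3C[C@H]12 | intermediate
13 | eudesm-3-ene-8α,11-diol (5α-H; 7α-H; 10β-CH3) | CC(C)(O)[C@H]1C[C@@H]2[C@](C)(CCC=C2C)C[C@@H]1O | intermediate
14 | 11-hydroxyeudesm-3-en-8-one (5α-H; 7α-H; 10β-CH3) | CC(C)(O)[C@H]1C[C@@H]2[C@](C)(CCC=C2C)CC1=O | intermediate
15 | 11-(methanesulfonyloxy)eudesm-3-en-8-one | CC(C)(OS(C)(=O)=O)[C@H]1C[C@@H]2[C@](C)(CCC=C2C)CC1=O | intermediate (not isolated)
16 | eudesma-3,7(11)-dien-8-one (5α-H; 10β-CH3) | CC(C)=C1C[C@@H]2[C@](C)(CCC=C2C)CC1=O | intermediate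
17 | 3α,4α-dihydroxyeudesm-7(11)-en-8-one (3R,4S,5R,10R) | CC(C)=C1C[C@@H]2[C@](C)(CC[C@@H](O)[C@@]2(C)O)CC1=O | intermediate
18 | angelic acid, (2Z)-2-methylbut-2-enoic acid | C/C=C(/C)C(=O)O | starting material
19 | angelic 2,4,6-trichlorobenzoic anhydride | C/C=C(/C)C(=O)OC(=O)c1c(Cl)cc(Cl)cc1Cl | intermediate (not isolated)
20 | 3α-angeloyloxy-4α-hydroxyeudesm-7(11)-en-8-one | CC(C)=C1C[C@@H]2[C@](C)(CC[C@@H](OC(=O)/C(C)=C\C)[C@@]2(C)O)CC1=O | intermediate
21 | 4α-acetoxy-3α-angeloyloxyeudesm-7(11)-en-8-one | CC(C)=C1C[C@@H]2[C@](C)(CC[C@@H](OC(=O)/C(C)=C\C)[C@@]2(C)OC(C)=O)CC1=O | intermediate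
22 | 4α-acetoxy-3α-angeloyloxy-7α-hydroperoxyeudesm-11-en-8-one (3R,4S,5R,7S,10R; CNP0360871.1) | C=C(C)[C@@]1(OO)C[C@@H]2[C@](C)(CC[C@@H](OC(=O)/C(C)=C\C)[C@@]2(C)OC(C)=O)CC1=O | target

**Total step count:** 15
**Longest linear sequence:** 13 steps (steps 1, 2, 5–15 from compound 1; the branch through steps 3 and 4 is equally long)

**Steps most likely to fail**

1. Step 8. The anti and syn transition states may lie too close in energy at 200 °C, so that trans ring-fusion selectivity is lost, and the slow cyclisation of the unactivated dienophile may let diene dimerisation compete. The fallback replaces the fused-dioxane lock by a gem-dioxy group at C8 and sets out from 10. Oxidation of the secondary hydroxyl (Dess–Martin periodinane, NaHCO3, CH2Cl2) would give (5R,7E)-5-(2-hydroxypropan-2-yl)-2,8-dimethyldeca-1,7,9-trien-4-one F1. Silylation of the tertiary hydroxyl with N-(trimethylsilyl)imidazole would give (5R,7E)-2,8-dimethyl-5-[2-(trimethylsilyloxy)propan-2-yl]deca-1,7,9-trien-4-one F2. Ketalisation under Noyori conditions (1,2-bis(trimethylsilyloxy)ethane, cat. TMSOTf, CH2Cl2, −78 to −20 °C) would give 2-[(3R,5E)-2,6-dimethyl-2-(trimethylsilyloxy)octa-5,7-dien-3-yl]-2-(2-methylprop-2-en-1-yl)-1,3-dioxolane F3, in which Thorpe–Ingold compression at C8 folds the tether and only the C7 substituent has to sit equatorial. Thermolysis as in step 8 would give 8,8-ethylenedioxy-11-(trimethylsilyloxy)eudesm-3-ene F4, and dilute aqueous acid (TsOH, acetone/H2O, rt) would remove ketal and silyl ether and return to the route at 14.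

2. Step 15. Singlet oxygen may instead abstract the axial β-hydrogen on C6 (oxygen ending on C11, the geminal pathway of α-substituted enones) or attack the β face, eroding regio- and facial selectivity. The fallback fixes the site of oxygenation through an enol ether and sets out from 21. Soft enolisation toward the γ-methyl (TMSOTf, Et3N, CH2Cl2, 0 °C) would give 4α-acetoxy-3α-angeloyloxy-8-(trimethylsilyloxy)eudesma-7,11-diene F5, whose enol ether carbon C7 is the nucleophilic site. Photooxygenation (O2, hν, tetraphenylporphyrin, CH2Cl2, −78 °C) by the silyl ene pathway (oxygen to C7 from the α face, silyl shift to the terminal oxygen) would give 4α-acetoxy-3α-angeloyloxy-7α-(trimethylsilylperoxy)eudesm-11-en-8-one F6. Methanolysis (MeOH, cat. PPTS, 0 °C) would return to the route at 22.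

3. Step 14. Acylation of the hindered tertiary 4α-hydroxyl may be so slow that base-induced acyl migration or Z to E isomerisation of the angelate takes over. The fallback reverses the order of the two esterifications and sets out from 17. Selective silylation of the secondary hydroxyl (TESCl, imidazole, DMF, 0 °C) would give 4α-hydroxy-3α-(triethylsilyloxy)eudesm-7(11)-en-8-one F7. Forcing acetylation with no angelate yet present (Ac2O, DMAP, Et3N, 60 °C) would give 4α-acetoxy-3α-(triethylsilyloxy)eudesm-7(11)-en-8-one F8. Acidic desilylation (HF·pyridine, THF, 0 °C), which avoids acyl migration, would give 4α-acetoxy-3α-hydroxyeudesm-7(11)-en-8-one F9. Yamaguchi angeloylation with anhydride 19 as in step 13 would return to the route at 21.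

**Further compounds**
F1 | step 8 | (5R,7E)-5-(2-hydroxypropan-2-yl)-2,8-dimethyldeca-1,7,9-trien-4-one | C=C/C(C)=C/C[C@@H](C(=O)CC(C)=C)C(C)(C)O
F2 | step 8 | (5R,7E)-2,8-dimethyl-5-[2-(trimethylsilyloxy)propan-2-yl]deca-1,7,9-trien-4-one | C=C/C(C)=C/C[C@@H](C(=O)CC(C)=C)C(C)(C)O[Si](C)(C)C
F3 | step 8 | 2-[(3R,5E)-2,6-dimethyl-2-(trimethylsilyloxy)octa-5,7-dien-3-yl]-2-(2-methylprop-2-en-1-yl)-1,3-dioxolane | C=C/C(C)=C/C[C@H](C(C)(C)O[Si](C)(C)C)C1(CC(C)=C)OCCO1
F4 | step 8 | 8,8-ethylenedioxy-11-(trimethylsilyloxy)eudesm-3-ene | CC(C)(O[Si](C)(C)C)[C@H]1C[C@@H]2[C@](C)(CCC=C2C)CC13OCCO3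
F5 | step 15 | 4α-acetoxy-3α-angeloyloxy-8-(trimethylsilyloxy)eudesma-7,11-diene | C=C(C)C=1C[C@@H]2[C@](C)(CC[C@@H](OC(=O)/C(C)=C\C)[C@@]2(C)OC(C)=O)CC=1O[Si](C)(C)C
F6 | step 15 | 4α-acetoxy-3α-angeloyloxy-7α-(trimethylsilylperoxy)eudesm-11-en-8-one | C=C(C)[C@@]1(OO[Si](C)(C)C)C[C@@H]2[C@](C)(CC[C@@H](OC(=O)/C(C)=C\C)[C@@]2(C)OC(C)=O)CC1=O
F7 | step 14 | 4α-hydroxy-3α-(triethylsilyloxy)eudesm-7(11)-en-8-one | CC(C)=C1C[C@@H]2[C@](C)(CC[C@@H](O[Si](CC)(CC)CC)[C@@]2(C)O)CC1=O
F8 | step 14 | 4α-acetoxy-3α-(triethylsilyloxy)eudesm-7(11)-en-8-one | CC(C)=C1C[C@@H]2[C@](C)(CC[C@@H](O[Si](CC)(CC)CC)[C@@]2(C)OC(C)=O)CC1=O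
F9 | step 14 | 4α-acetoxy-3α-hydroxyeudesm-7(11)-en-8-one | CC(C)=C1C[C@@H]2[C@](C)(CC[C@@H](O)[C@@]2(C)OC(C)=O)CC1=O
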